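# Total synthesis of CNP0353860.3 by oxidative radical bicyclisation of an α-benzyl β-keto ester

## Analysis of the target

The target is a trans-fused decalin (ring A = C1–C4, C5, C10; ring B = C5–C10) with an exocyclic methylene C4=C11. The methylene C15 on C9 links it to a 1,2,3,5-tetrasubstituted arene C1′–C6′ carrying a hydrogen sulfate on O2′, a free phenol on O3′ and a hydroxymethyl group on C5′.

Four contiguous stereocentres are present: C5 (S, quaternary, β-methyl C14), C10 (S, α-H), C9 (R, quaternary, β-methyl C13, α-arylmethyl) and C8 (S, β-methyl C12). C14 and C13 are 1,3-diaxial on the same face, C12 is equatorial and cis to C13, and the ring fusion is trans; the decalin is (1R,2S,4aS,8aS) in naphthalene numbering.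

The sensitive groups are:
- the 1,1-disubstituted alkene, which acid moves into the ring and which excludes any hydrogenation once it exists;
- the aryl sulfate monoester, which is acid-labile and itself a strong acid;
- the electron-rich monophenol;
- the benzylic alcohol para to O2′.

The difficulty lies in the two quaternary carbons C5 and C9 flanking C10, in the neopentylic C9–C15 link (which cannot be made by late substitution at C9), in C8 next to a quaternary centre, and in telling O2′ from O3′.

The strategy rests on one feature. C9 is quaternary, carries a one-carbon substituent (C13) and is adjacent to C8. With C13 at the ester level and C8 as a ketone, C9 is the α-carbon of a β-keto ester. The bonds C9–C10 and C4–C5 then map onto an (E)-C5=C10 alkene and a C4≡C11 alkyne, so one radical generated at C9 can close ring B and then ring A and leave C4=C11 behind.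

## Retrosynthetic reasoning

**30 ⇒ 28 ⇒ 27 (S–O2′).** The sulfate is the most fragile group and is introduced last but one. Sulfation must find O2′ as the only free hydroxyl, so O3′ and the benzylic oxygen carry silicon-based groups (SEM and TBDPS) that a single fluoride treatment removes in the presence of the sulfate anion. No acid and no hydrogenolysis is needed after the sulfate is in place.

**27 ⇒ 26 (O2′–allyl).** O2′ is carried as an allyl ether because it can be taken off with zerovalent palladium under neutral conditions, which the exocyclic alkene, the SEM acetal and the silyl ether survive. Methyl ethers were rejected here: their cleavage needs reagents that the C4=C11 alkene would not tolerate.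

**26 ⇒ 25 ⇒ 24 (C13–O).** The 9β-methyl group is the reduced form of the carbon that made the radical chemistry possible. The neopentyl C13–O bond cannot be cut by substitution, so it is cut homolytically through xanthate 25.

**24 ⇒ 22 ⇒ 21 ⇒ 20 ⇒ 19 ⇒ 18 (C8–C12 and C8–O).** C12 is added to the C8 ketone of 18 as a methyl nucleophile and the tertiary oxygen is then removed by a radical. Hydrogenation of a C8 alkene is excluded by C4=C11. A planar C8 radical takes hydrogen on the α face, opposite the axial C13 arm, which is the required configuration. The tertiary alcohol is hindered, so it is derivatised intramolecularly: after hydride reduction of both esters (20) and silylation of the benzylic alcohol (21), the C13 carbinol and the 8β-hydroxyl are bridged as cyclic thionocarbonate 22. This opens at the tertiary carbon and returns the C13 alcohol 24.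

**18 ⇒ 17 (C9–C10 and C4–C5, key disconnection).** Both ring bonds are cut to give the acyclic enynyl β-keto ester 17. Forward, one-electron oxidation of the keto ester by trivalent manganese gives the C9 radical. Ring B closes on C10, the C5 radical closes ring A on the alkyne, and the vinyl radical is reduced by the alcohol solvent. Cutting here turns a bicyclic problem with three stereocentres into an open chain with one (E)-alkene. The ester on C9 is a chiral alcohol (13), so the two faces of the C9 radical differ.

**17 ⇒ 16 + 12 (C9–C15) and 16 ⇒ 15 + 5 (C6–C7).** The arylmethyl group is attached by enolate alkylation at the doubly activated C9. The chain is attached by γ-alkylation of the acetoacetate dianion of 15 with allylic bromide 5. The γ-alkylation comes first because the aryl ester of 12 would not survive the dianion conditions.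

**15 ⇒ 13 + 14.** The auxiliary ester is made by transesterification.

**5 ⇒ 4 ⇒ 3 ⇒ 1 (via 2).** The (E)-trisubstituted alkene, the only stereochemical information in the chain, comes from a stabilised Wittig olefination of aldehyde 2, followed by reduction and bromination.

**12 ⇒ 11 ⇒ 10 ⇒ 9 ⇒ 8 ⇒ 7 ⇒ 6.** All arene carbons and oxygens are present after ortho-formylation of 6. O2′ and O3′ are told apart at the stage of catechol 8, where O2′–H is ortho to the aldehyde and para to the ester and much the more acidic. The selectivity question of the end game is thus settled on a simple early intermediate.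

## Alternatives that were turned down

**Alternative 1:** C9–C10 is disconnected by a [3,3] shift and C5–C6 by enolate alkylation, starting from a chiral-pool ring A enone. Forward, a potassium alkoxide at C4 drives an anionic oxy-Cope rearrangement across C10=C5–C4–CH2–C8=C9, and the C5 enolate is C-allylated to give A1; no ring is closed.
- For it: the absolute configuration comes from the starting material and a concerted chair transition state, with no auxiliary and no facial model. The C4 oxygen survives for a very late methylenation, so the sensitive C4=C11 alkene need not be carried through reductions. On both points it is stronger than the chosen route.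
- Against it: the configuration at C9 depends on a geometrically pure tetrasubstituted C8=C9 alkene and on chair versus boat. The new bond joins a fully substituted C9 to a ring carbon beside the future quaternary C5, where fragmentation of the alkoxide can compete. After A1, ring B still has to be closed to a hindered trisubstituted alkene, C8 set by hydrogenation, the extra ring A oxygen removed and C4 methylenated.
- Comparison: the chosen route needs only a trisubstituted (E)-alkene made by a Wittig reaction, and closes both rings with three stereocentres in the step where this alternative closes none.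

**Alternative 2:** the arene bonds C1′–C6′ and C2′–C3′ are disconnected, so the benzene ring is built last on a finished decalin. Forward, a silyloxy-alkyne terminus C1′≡C2′ attached to C15 adds across a pyranone diene and the bridged adduct aromatises by decarboxylation to give A2.
- For it: O2′ (silyl) and O3′ (4-methoxybenzyl) are born differentiated, with regiochemistry set by polarisation. This is a cleaner answer to the sulfation-site problem than the chosen route, which relies on the acidity difference in catechol 8.
- Against it: the step makes no stereocentre and no ring of the terpenoid part. The whole C5/C8/C9/C10 problem remains and needs its own synthesis of a length comparable to the chosen route. The silyloxy-alkyne sits on a neopentylic carbon and is sensitive, the cycloaddition needs heat next to C4=C11, and the 4-methoxybenzyl group would have to leave after sulfation.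
- Comparison: the chosen route spends its key step on the hard part of the molecule and brings the arene in by a simple alkylation.

**Alternative 3:** C9–C10 is disconnected by an Ireland–Claisen rearrangement of a six-membered lactone (O–C1–C10–C5–C6–C7) with an alkenyl group on C7. Forward, the silyl ketene acetal rearranges through a boat, O–C7 breaks and ring B appears as the C7=C8 cyclohexene acid A3.
- For it: chirality transfer within a cyclic transition state is more predictable than facial control by a remote auxiliary, and the C7=C8 alkene could be hydrogenated before C4=C11 exists. It is stronger on both points.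
- Against it: it again needs a stereodefined tetrasubstituted C8=C9 alkene. The quaternary C5 and the C7 carbinol must be set beforehand, so C5 is not created by the key step. The shift joins two heavily substituted termini. Ring A must afterwards be annulated from the C1 acid and the C4 siloxymethyl group, followed by C8 reduction and C4 methylenation.
- Comparison: the chosen route makes C5, C9 and C10 and both rings at once from a precursor assembled by three alkylation-type steps.

Key step: step 13

Remark: induction by auxiliary 13 is described by a rotamer model (ester C=O s-cis to the C9–C8 bond, phenyl over one face of C9); the enantiomer that gives 18 is meant.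

Remark: the target is drawn as the free hydrogen sulfate, so the last step ends with a cold proton exchange; the salt 29 is the form to store.

Group symbols used in the names:
- R* = 5-methyl-2-(2-phenylpropan-2-yl)cyclohexyl (the 8-phenylmenthyl group)
- SEM = [2-(trimethylsilyl)ethoxy]methyl
- TBDPS = tert-butyldiphenylsilyl
- ArE = 2-(prop-2-en-1-yloxy)-5-(methoxycarbonyl)-3-(SEM-oxy)phenyl
- ArH = 2-(prop-2-en-1-yloxy)-5-(hydroxymethyl)-3-(SEM-oxy)phenyl
- ArS = 2-(prop-2-en-1-yloxy)-5-[(TBDPS-oxy)methyl]-3-(SEM-oxy)phenyl
- Decalin locants are C1–C15 as in the analysis; α is the face of H10, β the face of C14.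

## Route

Step 1
Reactants: 1 hex-5-yn-1-ol
Product: 3 ethyl (2E)-2-methyloct-2-en-7-ynoate, via hex-5-ynal 2 (not isolated)
Conditions: TEMPO (2,2,6,6-tetramethylpiperidin-1-oxyl, 10 mol%), PhI(OAc)2, CH2Cl2, rt; then Ph3P=C(CH3)CO2Et, rt
Reagents that add atoms: ethyl 2-(triphenyl-λ5-phosphanylidene)propanoate, CCOC(=O)C(C)=P(c1ccccc1)(c1ccccc1)c1ccccc1
Why: Oxoammonium oxidation stops at the volatile aldehyde, which is trapped in the same flask by the stabilised ylide (tandem oxidation–Wittig olefination); the α-methyl ester ylide should give the (E)-enoate, which fixes the C5=C10 geometry that later dictates the trans ring fusion.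

Step 2
Reactants: 3 ethyl (2E)-2-methyloct-2-en-7-ynoate
Product: 4 (2E)-2-methyloct-2-en-7-yn-1-ol
Conditions: DIBAL-H (2.2 equiv), CH2Cl2, −78 to 0 °C
Reagents that add atoms: none
Why: 1,2-Reduction of a conjugated ester by DIBAL-H gives the allylic alcohol and leaves the alkene geometry and the terminal alkyne untouched.

Step 3
Reactants: 4 (2E)-2-methyloct-2-en-7-yn-1-ol
Product: 5 (6E)-8-bromo-7-methyloct-6-en-1-yne
Conditions: CBr4, PPh3, CH2Cl2, 0 °C
Reagents that add atoms: tetrabromomethane, BrC(Br)(Br)Br
Why: Appel bromination of a primary allylic alcohol proceeds under neutral conditions by direct displacement, so neither allylic transposition nor loss of the (E) geometry is expected.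

Step 4
Reactants: 6 methyl 4-hydroxy-3-methoxybenzoate
Product: 7 methyl 3-formyl-4-hydroxy-5-methoxybenzoate
Conditions: hexamethylenetetramine, CF3CO2H, 90 °C; then H2O, 60 °C
Reagents that add atoms: hexamethylenetetramine, C1N2CN3CN1CN(C2)C3; water, O
Why: In the Duff formylation the iminium electrophile attacks ortho to the free phenol; the only open ortho position is the future C1′ and the para position is blocked by the ester, so one regioisomer is expected.

Step 5
Reactants: 7 methyl 3-formyl-4-hydroxy-5-methoxybenzoate
Product: 8 methyl 3-formyl-4,5-dihydroxybenzoate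
Conditions: AlCl3, pyridine, CH2Cl2, reflux; then 1 M HCl
Reagents that add atoms: none
Why: Chelation-assisted O-demethylation: aluminium binds the phenoxide and the neighbouring methoxy oxygen and pyridine removes the methyl group, so only the ether next to the free hydroxyl is cleaved and the methyl ester stays.

Step 6
Reactants: 8 methyl 3-formyl-4,5-dihydroxybenzoate
Product: 9 methyl 3-formyl-5-hydroxy-4-(prop-2-en-1-yloxy)benzoate
Conditions: allyl bromide (1.05 equiv), NaHCO3, NaI (cat.), DMF, 40 °C
Reagents that add atoms: allyl bromide, C=CCBr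
Why: Williamson etherification of the monoanion: the hydroxyl that becomes O2′ is ortho to the aldehyde and para to the ester and much the more acidic, so hydrogencarbonate forms only that phenoxide and one equivalent of halide should alkylate it.

Step 7
Reactants: 9 methyl 3-formyl-5-hydroxy-4-(prop-2-en-1-yloxy)benzoate
Product: 10 methyl 3-formyl-4-(prop-2-en-1-yloxy)-5-(SEM-oxy)benzoate
Conditions: SEMCl, i-Pr2NEt, CH2Cl2, 0 °C to rt
Reagents that add atoms: 2-(trimethylsilyl)ethoxymethyl chloride, C[Si](C)(C)CCOCCl
Why: The remaining phenol (future O3′) is alkylated by the α-chloro ether under amine base; SEM is chosen because it resists hydride, organometallic and radical conditions and leaves with fluoride at the end.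

Step 8
Reactants: 10 methyl 3-formyl-4-(prop-2-en-1-yloxy)-5-(SEM-oxy)benzoate
Product: 11 methyl 3-(hydroxymethyl)-4-(prop-2-en-1-yloxy)-5-(SEM-oxy)benzoate
Conditions: NaBH4, MeOH–THF, 0 °C
Reagents that add atoms: none
Why: Borohydride reduces the aldehyde chemoselectively in the presence of the benzoate ester.

Step 9
Reactants: 11 methyl 3-(hydroxymethyl)-4-(prop-2-en-1-yloxy)-5-(SEM-oxy)benzoate
Product: 12 methyl 3-(bromomethyl)-4-(prop-2-en-1-yloxy)-5-(SEM-oxy)benzoate
Conditions: CBr4, PPh3, CH2Cl2, 0 °C
Reagents that add atoms: tetrabromomethane, BrC(Br)(Br)Br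
Why: Appel bromination is neutral, so the SEM acetal and the allyl ether are spared; the ester keeps the benzylic bromide from being too labile to handle.

Step 10
Reactants: 13 8-phenylmenthol (enantiomer chosen to give 18); 14 methyl acetoacetate
Product: 15 R* 3-oxobutanoate
Conditions: 4-(dimethylamino)pyridine (cat.), toluene, reflux, 4 Å molecular sieves
Reagents that add atoms: none
Why: Amine-catalysed transesterification of a β-keto ester (through its acylketene/enol manifold) works with hindered secondary alcohols and is driven by removal of methanol.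

Step 11
Reactants: 15 R* 3-oxobutanoate; 5 (6E)-8-bromo-7-methyloct-6-en-1-yne
Product: 16 R* (6E)-6-methyl-3-oxododec-6-en-11-ynoate
Conditions: NaH, THF, 0 °C; n-BuLi, 0 °C; then 5, 0 °C to rt; then aq. NH4Cl
Reagents that add atoms: none
Why: Acetoacetate dianion γ-alkylation: the terminal carbanion reacts with the primary allylic bromide by direct displacement faster than it deprotonates the alkyne, forming C6–C7 without touching the alkene geometry.

Step 12
Reactants: 16 R* (6E)-6-methyl-3-oxododec-6-en-11-ynoate; 12 methyl 3-(bromomethyl)-4-(prop-2-en-1-yloxy)-5-(SEM-oxy)benzoate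
Product: 17 R* (6E)-2-(ArE-methyl)-6-methyl-3-oxododec-6-en-11-ynoate (both C2 epimers)
Conditions: NaH, THF–DMF, 0 °C; then 12, n-Bu4NI (cat.), rt
Reagents that add atoms: none
Why: C-Alkylation of the sodium enolate of a β-keto ester with a benzylic bromide forms C9–C15; the product is hindered and less acidic, so a second alkylation is not expected, and the epimeric mixture at C9 is irrelevant because C9 becomes planar in the next step.

Step 13
Reactants: 17 R* (6E)-2-(ArE-methyl)-6-methyl-3-oxododec-6-en-11-ynoate
Product: 18 R* 9α-(ArE-methyl)-5β-methyl-4(11)-methylidene-8-oxo-10αH-trans-decalin-9β-carboxylate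
Conditions: Mn(OAc)3·2H2O (2.5 equiv), degassed EtOH–AcOH (4:1), 0.02 M, 60 °C
Reagents that add atoms: none
Why: Slow enolisation of the α-benzyl keto ester gives a trivalent-manganese enolate that loses divalent manganese to the free, electrophilic C9 radical, so both C9 epimers of 17 converge. The closest known reaction type is the oxidative free-radical polyene cyclisation of α-substituted β-keto esters with alkyne termination in an alcohol solvent and with 8-phenylmenthyl esters as chiral controllers. Ring B closes 6-endo-trig by attack of C9 on the less substituted C10, giving the tertiary C5 radical; ring A closes 6-exo-dig by attack of C5 on C4, and the C11 vinyl radical abstracts hydrogen from ethanol, whose radical consumes the second equivalent of oxidant. C9 is set by the chair transition state with the ketone in the ring: the ester lies anti to the ketone C=O and syn to C7 and therefore ends axial (β), with the arylmethyl group equatorial. C10 is set by the (E)-alkene, which places the C1 chain equatorial and H10 axial and anti to C13; C5 is set by chair-like closure of ring A through an equatorial bond, giving the trans fusion with C14 axial and syn to C13. The absolute sense comes from the auxiliary: with the carbinol C–H eclipsing the ester C=O and the C=O turned toward C7, the phenyl ring stacks over one face of C9, and the enantiomer is chosen for C10 to bond to the Re face. The step needs 6-endo over 5-exo closure (secured by the trisubstituted alkene), ring A closure before the C5 radical is oxidised or reduced (no copper salt, high dilution, limited ethanol), and face selectivity at C9. Because the auxiliary stays in the product, the minor-face isomer is a diastereomer and should be removable by chromatography.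

Step 14
Reactants: 18 R* 9α-(ArE-methyl)-5β-methyl-4(11)-methylidene-8-oxo-10αH-trans-decalin-9β-carboxylate
Product: 19 R* 9α-(ArE-methyl)-8β-hydroxy-5β,8α-dimethyl-4(11)-methylidene-10αH-trans-decalin-9β-carboxylate
Conditions: CeCl3 (anhydrous), MeLi, THF, −78 °C; then H2O
Reagents that add atoms: methyllithium (delivered as MeCeCl2), [Li]C
Why: Organocerium 1,2-addition: the weakly basic reagent suppresses enolisation toward C7 and retro-aldol cleavage, and at −78 °C the ketone should react before the para-alkoxybenzoate and the shielded C13 ester. Attack on the α face, away from the axial 9β-ester, should give the 8β-alcohol, the epimer that can later be bridged to C13.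

Step 15
Reactants: 19 R* 9α-(ArE-methyl)-8β-hydroxy-5β,8α-dimethyl-4(11)-methylidene-10αH-trans-decalin-9β-carboxylate
Product: 20 9α-(ArH-methyl)-9β-(hydroxymethyl)-5β,8α-dimethyl-4(11)-methylidene-10αH-trans-decalin-8β-ol
Conditions: LiAlH4, THF, 0 °C to reflux
Reagents that add atoms: none
Why: Hydride reduction of both esters: the C8 alkoxyaluminate can deliver hydride intramolecularly to the hindered C13 ester, the aryl ester is reduced as well, and auxiliary 13 is released for recovery.

Step 16
Reactants: 20 9α-(ArH-methyl)-9β-(hydroxymethyl)-5β,8α-dimethyl-4(11)-methylidene-10αH-trans-decalin-8β-ol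
Product: 21 9α-(ArS-methyl)-9β-(hydroxymethyl)-5β,8α-dimethyl-4(11)-methylidene-10αH-trans-decalin-8β-ol
Conditions: TBDPSCl (1.05 equiv), imidazole, CH2Cl2, 0 °C
Reagents that add atoms: tert-butyl(chloro)diphenylsilane, CC(C)(C)[Si](Cl)(c1ccccc1)c1ccccc1
Why: Steric differentiation in silylation: the bulky chloride should react at the open benzylic alcohol and not at the neopentylic C13 carbinol or the tertiary C8 hydroxyl.

Step 17
Reactants: 21 9α-(ArS-methyl)-9β-(hydroxymethyl)-5β,8α-dimethyl-4(11)-methylidene-10αH-trans-decalin-8β-ol
Product: 22 cyclic thionocarbonate (1,3-dioxane-2-thione) bridging O13 and the 8β-oxygen of 21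
Conditions: 1,1′-thiocarbonyldiimidazole, 4-(dimethylamino)pyridine, toluene, 110 °C
Reagents that add atoms: 1,1′-thiocarbonyldiimidazole, S=C(n1ccnc1)n1ccnc1
Why: Cyclic thionocarbonate formation from a 1,3-diol: the primary alcohol is thioacylated first and the tertiary 8β-hydroxyl, gauche to the axial C13 arm, closes the six-membered ring intramolecularly, which avoids an intermolecular acylation of a hindered tertiary alcohol.

Step 18
Reactants: 22 cyclic thionocarbonate bridging O13 and the 8β-oxygen
Product: 24 [9α-(ArS-methyl)-5β,8β-dimethyl-4(11)-methylidene-10αH-trans-decalin-9β-yl]methanol, via stannyl thiolcarbonate 23 (not isolated)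
Conditions: Bu3SnH, azobisisobutyronitrile (cat.), toluene, 110 °C, slow addition; then K2CO3 (cat.), MeOH–H2O, rt
Reagents that add atoms: none
Why: Radical deoxygenation of a cyclic thionocarbonate: the stannyl radical adds to sulfur and the adduct fragments toward the more stable tertiary C8 radical. Bu3SnH should deliver hydrogen to the α face (axial approach, the β face being covered by the axial C13 arm), which sets C8 as S with the methyl group β and equatorial; methanolysis of 23 releases the C13 alcohol.

Step 19
Reactants: 24 [9α-(ArS-methyl)-5β,8β-dimethyl-4(11)-methylidene-10αH-trans-decalin-9β-yl]methanol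
Product: 25 O-{[9α-(ArS-methyl)-5β,8β-dimethyl-4(11)-methylidene-10αH-trans-decalin-9β-yl]methyl} S-methyl carbonodithioate
Conditions: NaH, imidazole (cat.), THF, 0 °C to rt; CS2; then MeI
Reagents that add atoms: carbon disulfide, S=C=S; iodomethane, CI
Why: Xanthate formation (alkoxide addition to carbon disulfide, then S-methylation); the substrate no longer has a β-hydroxy ester, so the basic conditions cannot trigger a retro-aldol cleavage.

Step 20
Reactants: 25 O-{[9α-(ArS-methyl)-5β,8β-dimethyl-4(11)-methylidene-10αH-trans-decalin-9β-yl]methyl} S-methyl carbonodithioate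
Product: 26 9α-(ArS-methyl)-5β,8β,9β-trimethyl-4(11)-methylidene-10αH-trans-decalin
Conditions: Bu3SnH, 1,1′-azobis(cyclohexanecarbonitrile) (cat.), xylene, 130 °C
Reagents that add atoms: none
Why: Barton–McCombie deoxygenation turns the neopentylic C13 carbinol into the 9β-methyl group without substitution or hydrogenation chemistry; scission of a primary C–O bond needs the higher temperature, which the allyl ether (both ortho positions blocked) should tolerate, and no stereocentre is involved.

Step 21
Reactants: 26 9α-(ArS-methyl)-5β,8β,9β-trimethyl-4(11)-methylidene-10αH-trans-decalin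
Product: 27 2-{[5β,8β,9β-trimethyl-4(11)-methylidene-10αH-trans-decalin-9α-yl]methyl}-4-[(TBDPS-oxy)methyl]-6-(SEM-oxy)phenol
Conditions: Pd(PPh3)4 (5 mol%), morpholine, THF, 40 °C
Reagents that add atoms: none
Why: Tsuji–Trost deallylation: zerovalent palladium ionises the aryl allyl ether to a π-allyl complex that morpholine captures; the conditions are neutral and leave the exocyclic alkene, the SEM acetal and the silyl ether alone.

Step 22
Reactants: 27 2-{[5β,8β,9β-trimethyl-4(11)-methylidene-10αH-trans-decalin-9α-yl]methyl}-4-[(TBDPS-oxy)methyl]-6-(SEM-oxy)phenol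
Product: 28 sodium 2-{[5β,8β,9β-trimethyl-4(11)-methylidene-10αH-trans-decalin-9α-yl]methyl}-4-[(TBDPS-oxy)methyl]-6-(SEM-oxy)phenyl sulfate
Conditions: SO3·pyridine (5 equiv), pyridine, 50 °C; then aq. NaHCO3
Reagents that add atoms: sulfur trioxide–pyridine complex, O=S(=O)([O-])[n+]1ccccc1; sodium hydrogencarbonate, [Na+].OC([O-])=O
Why: O-Sulfation of a phenol by an amine–sulfur trioxide complex; O2′ is the only free hydroxyl, so the site is unambiguous, and the basic medium protects the SEM acetal and the alkene.

Step 23
Reactants: 28 sodium 2-{[5β,8β,9β-trimethyl-4(11)-methylidene-10αH-trans-decalin-9α-yl]methyl}-4-[(TBDPS-oxy)methyl]-6-(SEM-oxy)phenyl sulfate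
Product: 30 2-{[(1R,2S,4aS,8aS)-1,2,4a-trimethyl-5-methylidenedecahydronaphthalen-1-yl]methyl}-6-hydroxy-4-(hydroxymethyl)phenyl hydrogen sulfate, via tetrabutylammonium sulfate salt 29 (not isolated)
Conditions: Bu4NF (6 equiv), THF, 55 °C; then sulfonic acid cation-exchange resin (H+ form), MeOH–H2O, 0 °C
Reagents that add atoms: none
Why: Fluoride-mediated desilylation removes the TBDPS ether and fragments the SEM group by β-silyl elimination; the sulfate monoester anion is inert to fluoride, and a brief cold proton exchange should give the acid form without moving the exocyclic alkene.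

## Compound list

1 | hex-5-yn-1-ol | C#CCCCCO | starting material
2 | hex-5-ynal (formed in the flask) | C#CCCCC=O | intermediate
3 | ethyl (2E)-2-methyloct-2-en-7-ynoate | C#CCCC/C=C(\C)C(=O)OCC | intermediate
4 | (2E)-2-methyloct-2-en-7-yn-1-ol | C#CCCC/C=C(\C)CO | intermediate
5 | (6E)-8-bromo-7-methyloct-6-en-1-yne | C#CCCC/C=C(\C)CBr | intermediate
6 | methyl 4-hydroxy-3-methoxybenzoate (methyl vanillate) | COC(=O)c1ccc(O)c(OC)c1 | starting material
7 | methyl 3-formyl-4-hydroxy-5-methoxybenzoate | COC(=O)c1cc(C=O)c(O)c(OC)c1 | intermediate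
8 | methyl 3-formyl-4,5-dihydroxybenzoate | COC(=O)c1cc(C=O)c(O)c(O)c1 | intermediate
9 | methyl 3-formyl-5-hydroxy-4-(prop-2-en-1-yloxy)benzoate | COC(=O)c1cc(C=O)c(OCC=C)c(O)c1 | intermediate
10 | methyl 3-formyl-4-(prop-2-en-1-yloxy)-5-{[2-(trimethylsilyl)ethoxy]methoxy}benzoate | COC(=O)c1cc(C=O)c(OCC=C)c(OCOCC[Si](C)(C)C)c1 | intermediate
11 | methyl 3-(hydroxymethyl)-4-(prop-2-en-1-yloxy)-5-{[2-(trimethylsilyl)ethoxy]methoxy}benzoate | COC(=O)c1cc(CO)c(OCC=C)c(OCOCC[Si](C)(C)C)c1 | intermediate
12 | methyl 3-(bromomethyl)-4-(prop-2-en-1-yloxy)-5-{[2-(trimethylsilyl)ethoxy]methoxy}benzoate | COC(=O)c1cc(CBr)c(OCC=C)c(OCOCC[Si](C)(C)C)c1 | intermediate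
13 | 8-phenylmenthol, 5-methyl-2-(2-phenylpropan-2-yl)cyclohexan-1-ol (one enantiomer; all SMILES omit its stereocentres) | CC(C)(c1ccccc1)C1CCC(C)CC1O | starting material
14 | methyl acetoacetate | COC(=O)CC(C)=O | starting material
15 | 8-phenylmenthyl 3-oxobutanoate | CC(=O)CC(=O)OC1CC(C)CCC1C(C)(C)c1ccccc1 | intermediate
16 | 8-phenylmenthyl (6E)-6-methyl-3-oxododec-6-en-11-ynoate | C#CCCC/C=C(\C)CCC(=O)CC(=O)OC1CC(C)CCC1C(C)(C)c1ccccc1 | intermediate
17 | 8-phenylmenthyl (6E)-2-(arylmethyl)-6-methyl-3-oxododec-6-en-11-ynoate, aryl = ArE, both C2 epimers (cyclisation precursor) | C#CCCC/C=C(\C)CCC(=O)C(Cc1cc(C(=O)OC)cc(OCOCC[Si](C)(C)C)c1OCC=C)C(=O)OC1CC(C)CCC1C(C)(C)c1ccccc1 | intermediate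
18 | trans-decalin keto diester: C4=C11, C8 ketone, 9β-CO2R* (axial), 9α-CH2ArE, 5β-CH3, 10α-H | C=C1CCC[C@H]2[C@](C(=O)OC3CC(C)CCC3C(C)(C)c3ccccc3)(Cc3cc(C(=O)OC)cc(OCOCC[Si](C)(C)C)c3OCC=C)C(=O)CC[C@]12C | intermediate
19 | tertiary alcohol of 18: 8β-OH, 8α-CH3 | C=C1CCC[C@H]2[C@](C(=O)OC3CC(C)CCC3C(C)(C)c3ccccc3)(Cc3cc(C(=O)OC)cc(OCOCC[Si](C)(C)C)c3OCC=C)[C@@](C)(O)CC[C@]12C | intermediate
20 | triol: 9β-CH2OH, 8β-OH, 8α-CH3, 9α-CH2ArH | C=C1CCC[C@H]2[C@](CO)(Cc3cc(CO)cc(OCOCC[Si](C)(C)C)c3OCC=C)[C@@](C)(O)CC[C@]12C | intermediate
21 | diol with the benzylic alcohol as TBDPS ether (9α-CH2ArS) | C=C1CCC[C@H]2[C@](CO)(Cc3cc(CO[Si](c4ccccc4)(c4ccccc4)C(C)(C)C)cc(OCOCC[Si](C)(C)C)c3OCC=C)[C@@](C)(O)CC[C@]12C | intermediate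
22 | cyclic thionocarbonate (1,3-dioxane-2-thione) bridging O13 and the 8β-oxygen | C=C1CCC[C@H]2[C@@]3(Cc4cc(CO[Si](c5ccccc5)(c5ccccc5)C(C)(C)C)cc(OCOCC[Si](C)(C)C)c4OCC=C)COC(=S)O[C@@]3(C)CC[C@]12C | intermediate
23 | 8β-methyl decalin with C13–O–C(=O)–S–SnBu3 (formed in the flask) | C=C1CCC[C@H]2[C@](COC(=O)S[Sn](CCCC)(CCCC)CCCC)(Cc3cc(CO[Si](c4ccccc4)(c4ccccc4)C(C)(C)C)cc(OCOCC[Si](C)(C)C)c3OCC=C)[C@@H](C)CC[C@]12C | intermediate
24 | C13 carbinol: 9β-CH2OH, 8β-CH3 (8S), 9α-CH2ArS | C=C1CCC[C@H]2[C@](CO)(Cc3cc(CO[Si](c4ccccc4)(c4ccccc4)C(C)(C)C)cc(OCOCC[Si](C)(C)C)c3OCC=C)[C@@H](C)CC[C@]12C | intermediate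
25 | S-methyl xanthate of 24 | C=C1CCC[C@H]2[C@](COC(=S)SC)(Cc3cc(CO[Si](c4ccccc4)(c4ccccc4)C(C)(C)C)cc(OCOCC[Si](C)(C)C)c3OCC=C)[C@@H](C)CC[C@]12C | intermediate
26 | 5β,8β,9β-trimethyl-4(11)-methylidene decalin with 9α-CH2ArS | C=C1CCC[C@H]2[C@](C)(Cc3cc(CO[Si](c4ccccc4)(c4ccccc4)C(C)(C)C)cc(OCOCC[Si](C)(C)C)c3OCC=C)[C@@H](C)CC[C@]12C | intermediate
27 | O2′ phenol (O3′ SEM, benzylic O TBDPS) | C=C1CCC[C@H]2[C@](C)(Cc3cc(CO[Si](c4ccccc4)(c4ccccc4)C(C)(C)C)cc(OCOCC[Si](C)(C)C)c3O)[C@@H](C)CC[C@]12C | intermediate
28 | sodium O2′ sulfate (O3′ SEM, benzylic O TBDPS) | C=C1CCC[C@H]2[C@](C)(Cc3cc(CO[Si](c4ccccc4)(c4ccccc4)C(C)(C)C)cc(OCOCC[Si](C)(C)C)c3OS(=O)(=O)[O-])[C@@H](C)CC[C@]12C.[Na+] | intermediate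
29 | tetrabutylammonium salt of the target sulfate (formed in the flask) | C=C1CCC[C@H]2[C@](C)(Cc3cc(CO)cc(O)c3OS(=O)(=O)[O-])[C@@H](C)CC[C@]12C.CCCC[N+](CCCC)(CCCC)CCCC | intermediate
30 | 2-{[(1R,2S,4aS,8aS)-1,2,4a-trimethyl-5-methylidenedecahydronaphthalen-1-yl]methyl}-6-hydroxy-4-(hydroxymethyl)phenyl hydrogen sulfate | C=C1CCC[C@H]2[C@](C)(Cc3cc(CO)cc(O)c3OS(=O)(=O)O)[C@@H](C)CC[C@]12C | target

## Step count and weak points

Total: 23 steps. Longest linear sequence: 18 steps (from 6 through steps 4–9 and 12–23).

**Step 13 (key step).** The most likely failure is bond formation on the wrong face of the C9 radical. The ester is pushed out of the radical plane by C7, and the phenyl shield may then be weak. The second danger is hydrogen transfer from ethanol to the tertiary C5 radical before ring A closes; this would be countered by a lower ethanol fraction. The fallback abandons auxiliary control: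
- It sets out from 14 (with 5 and 12). The dianion of 14 is alkylated with 5 to give methyl (6E)-6-methyl-3-oxododec-6-en-11-ynoate F1.
- Benzylation with 12 gives methyl (6E)-2-(ArE-methyl)-6-methyl-3-oxododec-6-en-11-ynoate F2.
- The same Mn(OAc)3·2H2O cyclisation gives the racemic bicycle with the same relative configuration. Its enantiomers are separated by preparative chromatography on a chiral stationary phase to give methyl 9α-(ArE-methyl)-5β-methyl-4(11)-methylidene-8-oxo-10αH-trans-decalin-9β-carboxylate F3.
- MeLi/CeCl3 gives methyl 9α-(ArE-methyl)-8β-hydroxy-5β,8α-dimethyl-4(11)-methylidene-10αH-trans-decalin-9β-carboxylate F4, and LiAlH4 reduction comes back to the route at 20.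

**Step 14.** The risks are methyl transfer to the aryl ester, because the hindered ketone reacts slowly, and retro-aldol cleavage of C8–C9 in the alkoxide. The fallback sets out from 18 and uses a sulfur ylide, which does not attack esters. Corey–Chaykovsky reaction with dimethylsulfonium methylide (Me3S+ I−, NaH, DMSO–THF) gives the spiro-epoxide R* 9α-(ArE-methyl)-5β-methyl-4(11)-methylidene-8α-methylene-8β-oxido (oxirane) decalin-9β-carboxylate F5. LiAlH4 then opens the oxirane at its CH2 terminus and reduces both esters, returning at 20.

**Step 18.** The radical adduct of the six-membered thionocarbonate may fragment slowly, or be reduced without C–O scission. The ring in step 17 forms only from the 8β-alcohol, so an unexpected facial outcome in step 14 would also stop the sequence here. Hydrogen transfer to the β face of C8 is the second concern. The fallback sets out from 19 and works for either C8 alcohol epimer: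
- Acylation with methyl chlorooxoacetate and 4-(dimethylamino)pyridine gives the tertiary methyl oxalate of 19 F6.
- Bu3SnH and azobisisobutyronitrile in toluene give R* 9α-(ArE-methyl)-5β,8β-dimethyl-4(11)-methylidene-10αH-trans-decalin-9β-carboxylate F7.
- LiAlH4 gives [9α-(ArH-methyl)-5β,8β-dimethyl-4(11)-methylidene-10αH-trans-decalin-9β-yl]methanol F8.
- Selective silylation with TBDPSCl returns at 24.

**Step 20.** The neopentylic primary C–O bond fragments slowly, so the adduct radical may be reduced instead, regenerating the alcohol or giving partially reduced sulfur products; the temperature also stresses the allyl ether. The fallback sets out from 24 and avoids a primary alkyl radical. Oxidation with Dess–Martin periodinane gives 9α-(ArS-methyl)-5β,8β-dimethyl-4(11)-methylidene-10αH-trans-decalin-9β-carbaldehyde F9. Condensation with 4-methylbenzenesulfonohydrazide gives its tosylhydrazone F10. Reduction with catecholborane followed by NaOAc·3H2O in warm CHCl3 expels sulfinate and dinitrogen and returns at 26.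

**Step 22.** O2′ is flanked by the C1′ substituent and the SEM ether, so sulfation may stop short, and the polar salt may be lost on purification. The fallback sets out from 27 and makes a neutral, chromatographable sulfate diester:
- 2,2,2-Trichloroethyl chlorosulfate, Et3N and 4-(dimethylamino)pyridine give the aryl 2,2,2-trichloroethyl sulfate of 27 F11.
- Zn and HCO2NH4 in MeOH remove the trichloroethyl group to give the ammonium aryl sulfate F12.
- The conditions of step 23 convert F12 into 29, where it returns to the route.

**Step 6.** Alkylation may also occur at the less acidic oxygen or twice, because the more acidic phenoxide is also the less nucleophilic one. The fallback sets out from 8 and reverses the order on the dianion. NaH (2.2 equiv) in DMSO and one equivalent of SEMCl react at the more nucleophilic, non-chelated oxygen to give methyl 3-formyl-4-hydroxy-5-(SEM-oxy)benzoate F13. Allyl bromide and K2CO3 in DMF then return at 10.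

## Further compounds

F1 | step 13 | methyl (6E)-6-methyl-3-oxododec-6-en-11-ynoate | C#CCCC/C=C(\C)CCC(=O)CC(=O)OC
F2 | step 13 | methyl (6E)-2-(ArE-methyl)-6-methyl-3-oxododec-6-en-11-ynoate (racemic) | C#CCCC/C=C(\C)CCC(=O)C(Cc1cc(C(=O)OC)cc(OCOCC[Si](C)(C)C)c1OCC=C)C(=O)OC
F3 | step 13 | methyl 9α-(ArE-methyl)-5β-methyl-4(11)-methylidene-8-oxo-10αH-trans-decalin-9β-carboxylate (resolved enantiomer) | C=C1CCC[C@H]2[C@](C(=O)OC)(Cc3cc(C(=O)OC)cc(OCOCC[Si](C)(C)C)c3OCC=C)C(=O)CC[C@]12C
F4 | step 13 | methyl 9α-(ArE-methyl)-8β-hydroxy-5β,8α-dimethyl-4(11)-methylidene-10αH-trans-decalin-9β-carboxylate | C=C1CCC[C@H]2[C@](C(=O)OC)(Cc3cc(C(=O)OC)cc(OCOCC[Si](C)(C)C)c3OCC=C)[C@@](C)(O)CC[C@]12C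
F5 | step 14 | spiro-epoxide of 18 at C8 (oxirane oxygen β, CH2 α) | C=C1CCC[C@H]2[C@](C(=O)OC3CC(C)CCC3C(C)(C)c3ccccc3)(Cc3cc(C(=O)OC)cc(OCOCC[Si](C)(C)C)c3OCC=C)[C@]3(CO3)CC[C@]12C
F6 | step 18 | tertiary methyl oxalate of 19 | C=C1CCC[C@H]2[C@](C(=O)OC3CC(C)CCC3C(C)(C)c3ccccc3)(Cc3cc(C(=O)OC)cc(OCOCC[Si](C)(C)C)c3OCC=C)[C@@](C)(OC(=O)C(=O)OC)CC[C@]12C
F7 | step 18 | R* 9α-(ArE-methyl)-5β,8β-dimethyl-4(11)-methylidene-10αH-trans-decalin-9β-carboxylate | C=C1CCC[C@H]2[C@](C(=O)OC3CC(C)CCC3C(C)(C)c3ccccc3)(Cc3cc(C(=O)OC)cc(OCOCC[Si](C)(C)C)c3OCC=C)[C@@H](C)CC[C@]12C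
F8 | step 18 | [9α-(ArH-methyl)-5β,8β-dimethyl-4(11)-methylidene-10αH-trans-decalin-9β-yl]methanol | C=C1CCC[C@H]2[C@](CO)(Cc3cc(CO)cc(OCOCC[Si](C)(C)C)c3OCC=C)[C@@H](C)CC[C@]12C
F9 | step 20 | 9α-(ArS-methyl)-5β,8β-dimethyl-4(11)-methylidene-10αH-trans-decalin-9β-carbaldehyde | C=C1CCC[C@H]2[C@](C=O)(Cc3cc(CO[Si](c4ccccc4)(c4ccccc4)C(C)(C)C)cc(OCOCC[Si](C)(C)C)c3OCC=C)[C@@H](C)CC[C@]12C
F10 | step 20 | (E)-tosylhydrazone of F9 | C=C1CCC[C@H]2[C@](/C=N/NS(=O)(=O)c3ccc(C)cc3)(Cc3cc(CO[Si](c4ccccc4)(c4ccccc4)C(C)(C)C)cc(OCOCC[Si](C)(C)C)c3OCC=C)[C@@H](C)CC[C@]12C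
F11 | step 22 | aryl 2,2,2-trichloroethyl sulfate of 27 | C=C1CCC[C@H]2[C@](C)(Cc3cc(CO[Si](c4ccccc4)(c4ccccc4)C(C)(C)C)cc(OCOCC[Si](C)(C)C)c3OS(=O)(=O)OCC(Cl)(Cl)Cl)[C@@H](C)CC[C@]12C
F12 | step 22 | ammonium aryl sulfate (O3′ SEM, benzylic O TBDPS) | C=C1CCC[C@H]2[C@](C)(Cc3cc(CO[Si](c4ccccc4)(c4ccccc4)C(C)(C)C)cc(OCOCC[Si](C)(C)C)c3OS(=O)(=O)[O-])[C@@H](C)CC[C@]12C.[NH4+]
F13 | step 6 | methyl 3-formyl-4-hydroxy-5-{[2-(trimethylsilyl)ethoxy]methoxy}benzoate | COC(=O)c1cc(C=O)c(O)c(OCOCC[Si](C)(C)C)c1
A1 | alternative 1 | 2-allyl-5-[(tert-butyldimethylsilyl)oxy]-3-{1-[2,3-dimethoxy-5-(methoxymethoxymethyl)phenyl]-2,3-dimethylbut-3-en-2-yl}-2-methylcyclohexan-1-one (ring A ketone, ring B open) | O=C1C[C@H](O[Si](C)(C)C(C)(C)C)C[C@@H]([C@](C)(Cc2cc(COCOC)cc(OC)c2OC)C(C)=C)[C@]1(C)CC=C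
A2 | alternative 2 | methyl 3-{[(1R,2S,4aS,8aS)-1,2,4a-trimethyl-5-methylidenedecahydronaphthalen-1-yl]methyl}-5-[(4-methoxybenzyl)oxy]-4-[(triisopropylsilyl)oxy]benzoate | C=C1CCC[C@H]2[C@](C)(Cc3cc(C(=O)OC)cc(OCc4ccc(OC)cc4)c3O[Si](C(C)C)(C(C)C)C(C)C)[C@@H](C)CC[C@]12C
A3 | alternative 3 | 6-{[(tert-butyldimethylsilyl)oxy]methyl}-2-{[2,3-dimethoxy-5-(methoxycarbonyl)phenyl]methyl}-2,3,6-trimethylcyclohex-3-ene-1-carboxylic acid (ring B acid) | CC(C)(C)[Si](C)(C)OC[C@@]1(C)CC=C(C)[C@@](C)(Cc2cc(C(=O)OC)cc(OC)c2OC)[C@@H]1C(=O)O
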